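Labdane numbering is used (decalin C1–C10, chain C11–C16, C17 on C8, C18/C19 on C4, C20 on C10). Late stage: the 15-acetate comes from the 8α,15-diol. The C8 carbinol comes from the 8α,17-epoxide of a C8=C17 alkene, which comes from a C8 ketone. The E C13=C14 alkene comes from a C13 methyl ketone by olefination.
Enabling feature: in ring B the carbinol carbon C8, the methine C9 and the methyl-bearing quaternary C10 are contiguous. At the ketone level C8(=O)–C9=C10(CH3) is a 3-methylcyclohexenone, with C10 as acceptor and C9 as enolate carbon, so one three-component operation makes both C10–C1 (allyl) and C9–C11 (vinyl ketone).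
Ring B, C4 and its two methyl groups are bought together as (+)-verbenone (1), whose extra C4–C7 bond (cyclobutane) is a temporary ring. It supplies the C5 stereocentre, shields one enone face (which sets C10) and later releases C4 as a tertiary cation.
Order of rings: ring B is present from the start. Ring A is closed in step 3 by opening C4–C7 and bonding C4 to the allyl terminus C3. C9 is then equilibrated next to the C8 ketone to the equatorial epimer.
Key step: step 1

Assumption: (1R,5R)-(+)-verbenone is taken as commercially available in high enantiomeric purity (it is the allylic oxidation product of (+)-alpha-pinene).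

Step 1
Reactants: 1 (1R,5R)-(+)-verbenone; 2 allyltrimethylsilane; 3 methyl vinyl ketone
Product: 5 4-allyl-4,6,6-trimethyl-3-(3-oxobutyl)bicyclo[3.1.1]heptan-2-one, via trichlorotitanium enolate 4 (not isolated)
Conditions: TiCl4, 2 (limiting), CH2Cl2, −78 → −40 °C; then 3, −78 → −20 °C; H2O
Reagents that add atoms: none
Why: TiCl4 binds the carbonyl of 1, the CH2= terminus of 2 attacks C10 (Hosomi–Sakurai conjugate allylation, loss of Me3SiCl), and the regiodefined enolate 4 then adds through C9 to the CH2= terminus (C11) of TiCl4-activated 3 (Michael addition), protonation on work-up giving 5. Both halves are known reaction types (Sakurai allylation builds quaternary carbons on beta,beta-disubstituted cyclic enones; chlorotitanium and silyl enolates add to vinyl ketones under TiCl4), and their union follows the known tandem format of conjugate addition followed by enolate trapping. No ring is closed in this step; it joins three commercial compounds and assembles 17 of the 20 skeletal carbons around C9 and C10. C10 is controlled by the CMe2 bridge (C4), which covers one face of the enone, so allyl enters anti to it and ends trans to C4 on the neighbouring C5, the relation that becomes the trans ring fusion. C9 is attacked on the same open face, which should place C11 cis to allyl (the later axial epimer); this is harmless because C9 stays alpha to the C8 ketone and is equilibrated in step 3. The step needs 1,4- instead of 1,2-allylation (soft allylsilane, carbonyl flanked by a bridgehead), bond formation at C9 and not C7 (only C9 belongs to enolate 4, and C7 is a bridgehead that cannot enolise), no free 2 left when 3 is added (2 is the limiting reagent), and an intact cyclobutane, which the low temperature secures.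

Step 2
Reactants: 5 4-allyl-4,6,6-trimethyl-3-(3-oxobutyl)bicyclo[3.1.1]heptan-2-one
Product: 6 methyl (E)-5-(4-allyl-4,6,6-trimethyl-2-oxobicyclo[3.1.1]heptan-3-yl)-3-methylpent-2-enoate
Conditions: (MeO)2P(O)CH2CO2Me, NaH, THF, 0 → 50 °C; E isomer separated by chromatography
Reagents that add atoms: trimethyl phosphonoacetate COC(=O)CP(=O)(OC)OC
Why: Horner–Wadsworth–Emmons olefination: the phosphonate anion attacks only the unhindered C13 methyl ketone because the C8 carbonyl is flanked by a bridgehead and the substituted C9, and the reversible addition favours the E-trisubstituted enoate, the minor Z isomer being removed.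

Step 3
Reactants: 6 methyl (E)-5-(4-allyl-4,6,6-trimethyl-2-oxobicyclo[3.1.1]heptan-3-yl)-3-methylpent-2-enoate
Product: 9 methyl (13E)-2α-chloro-8-oxo-17-norlabd-13-en-15-oate, via ring-opened tertiary chloride 7 (not isolated), via axial C9 epimer 8 (not isolated)
Conditions: SnCl4, CH2Cl2, −20 °C → rt; H2O; then K2CO3, MeOH, rt
Reagents that add atoms: tin tetrachloride Cl[Sn](Cl)(Cl)Cl
Why: Proposed new method: SnCl4 on the C8 carbonyl should trigger strain-releasing heterolysis of the C4–C7 cyclobutane bond to a tin enolate and the tertiary C4 cation (parked as chloride 7); once ring B has flipped so that the C4 group and the allyl group are both equatorial, C3 of the terminal alkene attacks C4 (6-endo-trig, Markovnikov, chair) and chloride caps the secondary C2 centre, which closes ring A as a trans-decalin because allyl and C4 are trans on C10/C5, and K2CO3/MeOH then moves the C9 chain from axial (8) to equatorial (9) through the C8 enolate; the closest known reactions are the SnCl4 opening of 4-aryl-6,6-dimethylbicyclo[3.1.1]heptan-2-ones with capture of the same cation by a phenol oxygen, and halide-terminated Prins-type cation–olefin cyclisations.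

Step 4
Reactants: 9 methyl (13E)-2α-chloro-8-oxo-17-norlabd-13-en-15-oate
Product: 10 methyl (13E)-8-oxo-17-norlabd-13-en-15-oate
Conditions: Bu3SnH, AIBN (cat.), toluene, 100 °C
Reagents that add atoms: none
Why: Radical chain dehalogenation: the tin radical abstracts the secondary chlorine and the C2 radical takes hydrogen from Bu3SnH, which erases the auxiliary C2 stereocentre and leaves the ketone, the enoate and C5, C9 and C10 untouched.

Step 5
Reactants: 10 methyl (13E)-8-oxo-17-norlabd-13-en-15-oate
Product: 11 methyl (13E)-labda-8(17),13-dien-15-oate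
Conditions: Ph3PCH3Br, KOt-Bu, toluene, rt → 60 °C
Reagents that add atoms: methyltriphenylphosphonium bromide C[P+](c1ccccc1)(c1ccccc1)c1ccccc1.[Br-]
Why: Wittig methylenation: the small non-stabilised ylide adds to the hindered C8 ketone while the beta,beta-disubstituted enoate is inert, and any enolisation can only return the equatorial, thermodynamically preferred C9 epimer.

Step 6
Reactants: 11 methyl (13E)-labda-8(17),13-dien-15-oate
Product: 12 methyl (13E)-8α,17-epoxylabd-13-en-15-oate
Conditions: mCPBA, CH2Cl2, 0 °C
Reagents that add atoms: 3-chloroperbenzoic acid O=C(OO)c1cccc(Cl)c1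
Why: Prilezhaev epoxidation: the electron-rich 1,1-disubstituted C8=C17 alkene reacts while the conjugated C13=C14 enoate does not, and the peracid should approach from the alpha face, away from the axial C10 methyl group, which places oxygen alpha (equatorial) on C8.

Step 7
Reactants: 12 methyl (13E)-8α,17-epoxylabd-13-en-15-oate
Product: 13 (13E)-labd-13-ene-8α,15-diol
Conditions: LiAlH4, THF, 0 °C → rt
Reagents that add atoms: none
Why: Hydride reduction: hydride opens the spiro epoxide by SN2 attack at the unhindered C17 methylene, so the C8–O bond and its alpha configuration are kept and C17 becomes the methyl group, while the enoate is reduced 1,2 to the E-allylic alcohol.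

Step 8
Reactants: 13 (13E)-labd-13-ene-8α,15-diol
Product: 14 (13E)-8α-hydroxylabd-13-en-15-yl acetate (target)
Conditions: Ac2O, pyridine, 0 °C → rt
Reagents that add atoms: acetic anhydride CC(=O)OC(C)=O
Why: Selective acylation: the primary allylic C15 hydroxyl is acetylated under conditions that leave the hindered tertiary C8 hydroxyl free.

Compound list
1 | (1R,5R)-(+)-verbenone, 4,6,6-trimethylbicyclo[3.1.1]hept-3-en-2-one | CC1=CC(=O)[C@@H]2C[C@H]1C2(C)C | starting material
2 | allyltrimethylsilane | C=CC[Si](C)(C)C | starting material
3 | methyl vinyl ketone (but-3-en-2-one) | CC(=O)C=C | starting material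
4 | trichlorotitanium enolate (C8=C9) of 4-allyl-4,6,6-trimethylbicyclo[3.1.1]heptan-2-one, allyl anti to the CMe2 bridge | Cl[Ti](Cl)(Cl)OC1=C[C@@](C)(CC=C)[C@H]2C[C@@H]1C2(C)C | intermediate
5 | 4-allyl-4,6,6-trimethyl-3-(3-oxobutyl)bicyclo[3.1.1]heptan-2-one, allyl and 3-oxobutyl both on the face opposite the CMe2 bridge | CC(=O)CC[C@@H]1C(=O)[C@@H]2C[C@@H](C2(C)C)[C@]1(C)CC=C | intermediate
6 | methyl (E)-5-(4-allyl-4,6,6-trimethyl-2-oxobicyclo[3.1.1]heptan-3-yl)-3-methylpent-2-enoate, ring stereocentres as in 5 | COC(=O)/C=C(\C)CC[C@@H]1C(=O)[C@@H]2C[C@@H](C2(C)C)[C@]1(C)CC=C | intermediate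
7 | methyl (E)-5-[2-allyl-3-(2-chloropropan-2-yl)-2-methyl-6-oxocyclohexyl]-3-methylpent-2-enoate, allyl trans to the chloroisopropyl group, chain cis to allyl (present in the flask as its tin enolate) | COC(=O)/C=C(\C)CC[C@H]1[C@@](C)(CC=C)[C@@H](CCC1=O)C(C)(C)Cl | intermediate
8 | methyl (13E)-2α-chloro-8-oxo-17-nor-9-epi-labd-13-en-15-oate, trans-decalin, C9 chain axial (alpha) | COC(=O)/C=C(\C)CC[C@H]1[C@@]2(C)C[C@@H](Cl)CC(C)(C)[C@@H]2CCC1=O | intermediate
9 | methyl (13E)-2α-chloro-8-oxo-17-norlabd-13-en-15-oate, 5α-H, 9α-H, 10β-CH3, equatorial chlorine | COC(=O)/C=C(\C)CC[C@@H]1[C@@]2(C)C[C@@H](Cl)CC(C)(C)[C@@H]2CCC1=O | intermediate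
10 | methyl (13E)-8-oxo-17-norlabd-13-en-15-oate, 5α-H, 9α-H, 10β-CH3 | COC(=O)/C=C(\C)CC[C@@H]1[C@@]2(C)CCCC(C)(C)[C@@H]2CCC1=O | intermediate
11 | methyl (13E)-labda-8(17),13-dien-15-oate, 5α-H, 9α-H, 10β-CH3 | COC(=O)/C=C(\C)CC[C@@H]1[C@@]2(C)CCCC(C)(C)[C@@H]2CCC1=C | intermediate
12 | methyl (13E)-8α,17-epoxylabd-13-en-15-oate, epoxide oxygen alpha on C8 | COC(=O)/C=C(\C)CC[C@@H]1[C@@]2(C)CCCC(C)(C)[C@@H]2CC[C@]13CO3 | intermediate
13 | (5S,8R,9R,10S,13E)-labd-13-ene-8α,15-diol | OC/C=C(\C)CC[C@@H]1[C@@]2(C)CCCC(C)(C)[C@@H]2CC[C@@]1(C)O | intermediate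
14 | (5S,8R,9R,10S,13E)-8α-hydroxylabd-13-en-15-yl acetate | CC(=O)OC/C=C(\C)CC[C@@H]1[C@@]2(C)CCCC(C)(C)[C@@H]2CC[C@@]1(C)O | target

Total step count: 8. Longest linear sequence: 8 steps (1 to 14).

Steps most likely to fail

Step 3 (Proposed new method). The C4 cation may be lost before ring A closes, by proton loss, by hydride shift from C5 or by skeletal shifts at the secondary C2 cation. The fallback sets out from 6 and comes back at 9. It separates ring opening from ring closure and uses known reactions. BF3·OEt2, Zn(OAc)2 and Ac2O open the cyclobutane of 6, as is known for 6,6-dimethylbicyclo[3.1.1]heptan-2-ones, to give the ring-opened enol acetate tertiary acetate F1. K2CO3 in MeOH cleaves the enol acetate and equilibrates C9 to give the keto tertiary acetate F2. TiCl4 in CH2Cl2 at −78 °C then ionises only the tertiary acetate of the conformationally relaxed cyclohexanone, and the chloride-terminated cation–olefin cyclisation gives 9.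

Step 1. The hindered enolate may capture the vinyl ketone too slowly, the vinyl ketone may polymerise, or the cyclobutane may open early under TiCl4. The fallback sets out from 1 and comes back at 5. It replaces the titanium tandem by copper and lithium chemistry with a silyl-activated acceptor. The allylcopper reagent made from allylMgBr, CuI and LiCl adds to 1 in the presence of Me3SiCl to give the trimethylsilyl enol ether F3. MeLi releases the regiodefined lithium enolate, which is trapped by 3-(trimethylsilyl)but-3-en-2-one to give the alpha-silyl diketone F4. KF in MeOH removes the silyl group and gives 5.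

Step 6. Facial selectivity in the epoxidation of the exocyclic alkene may be poor, which would erode the C8 configuration. The fallback sets out from 11 and comes back at 14. It installs the C8 oxygen by a radical hydration instead of epoxidation and hydride opening. i-Bu2AlH reduces 11 to the dienol F5, and Ac2O in pyridine gives the dienyl acetate F6. Mukaiyama hydration (Co(acac)2, PhSiH3, O2, then PPh3) transfers a hydrogen atom to the accessible C17 methylene in preference to the trisubstituted allylic acetate alkene. The tertiary C8 radical is then trapped by O2 from the open alpha face to give 14.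

Further compounds
F1 | step 3 | methyl (E)-5-[6-acetoxy-3-(2-acetoxypropan-2-yl)-2-allyl-2-methylcyclohex-5-en-1-yl]-3-methylpent-2-enoate, allyl trans to the acetoxyisopropyl group, chain cis to allyl | COC(=O)/C=C(\C)CC[C@H]1[C@@](C)(CC=C)[C@@H](CC=C1OC(C)=O)C(C)(C)OC(C)=O
F2 | step 3 | methyl (E)-5-[3-(2-acetoxypropan-2-yl)-2-allyl-2-methyl-6-oxocyclohexyl]-3-methylpent-2-enoate, allyl trans to the acetoxyisopropyl group, chain trans to allyl | COC(=O)/C=C(\C)CC[C@@H]1[C@@](C)(CC=C)[C@@H](CCC1=O)C(C)(C)OC(C)=O
F3 | step 1 | 4-allyl-4,6,6-trimethyl-2-(trimethylsilyloxy)bicyclo[3.1.1]hept-2-ene, allyl anti to the CMe2 bridge | C[Si](C)(C)OC1=C[C@@](C)(CC=C)[C@H]2C[C@@H]1C2(C)C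
F4 | step 1 | 4-allyl-4,6,6-trimethyl-3-[3-oxo-2-(trimethylsilyl)butyl]bicyclo[3.1.1]heptan-2-one, ring stereocentres as in 5, silyl-bearing carbon undefined | CC(=O)C(C[C@@H]1C(=O)[C@@H]2C[C@@H](C2(C)C)[C@]1(C)CC=C)[Si](C)(C)C
F5 | step 6 | (13E)-labda-8(17),13-dien-15-ol, 5α-H, 9α-H, 10β-CH3 | OC/C=C(\C)CC[C@@H]1[C@@]2(C)CCCC(C)(C)[C@@H]2CCC1=C
F6 | step 6 | (13E)-labda-8(17),13-dien-15-yl acetate, 5α-H, 9α-H, 10β-CH3 | CC(=O)OC/C=C(\C)CC[C@@H]1[C@@]2(C)CCCC(C)(C)[C@@H]2CCC1=C
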